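**Plan**
1. Kaurane numbering is used: ring A = C1–C5/C10; ring C = C8, C9, C11–C14; ring D = C8, C13–C16; C6 and C7 are the formyl carbons, C17 the CH2OH, C19 the CO2H.
2. The retrosynthesis cuts C9–C10 first (two halves), then C12–C13 (ring C) and C8–C9 in the C/D half, and C4–C19, C5–C6 and C10–C20 in the ring-A half.
3. Forward, ring D is present from the start as a cyclopentenone; ring C is closed onto it by an intramolecular aldol reaction (C12–C13) to the bicyclo[3.2.1]octane, then C16 becomes the exo diol and C12 an enone.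
4. Ring A is made separately as a cis-fused C19→C6 lactone with a C10 methylidene and joined to C9 by radical conjugate addition; C12 is then deoxygenated and C6/C7 oxidised; ring B is never closed.
5. Stereochemistry: C8 and C4 from Cu-catalysed asymmetric conjugate additions, C13 from the bridging closure, C16 from exo dihydroxylation, C5 from equilibration to the cis lactone, C9 and C10 from the coupling (enone face anti to the C15–C16 bridge, radical face anti to the lactone).
6. Enabling feature: in ring D, C8 and C13 are 1,3-related and C16 bears oxygen, so a C16 carbonyl makes C13 nucleophilic toward a C12 aldehyde at the end of the C9–C11–C12 chain on quaternary C8.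

Key step: step 5

Remark: the target is treated as the open aldehydo acid that is drawn; a possible ring–chain equilibrium between the C6 aldehyde and the C19 acid is not considered.

**Step 1**
Reactants: 1 3-ethoxycyclopent-2-en-1-one; 2 tributyl[(benzyloxy)methyl]stannane
Product: 5 3-[(benzyloxy)methyl]cyclopent-2-en-1-one, via (benzyloxy)methyllithium 3 (not isolated), via lithium alkoxide adduct 4 (not isolated)
Conditions: n-BuLi, THF, −78 °C; add 1, −78 → 0 °C; then 1 M HCl, rt
Reagents that add atoms: water, O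
Why: Tin–lithium exchange gives an α-alkoxymethyllithium that adds 1,2 to the vinylogous ester, and acid hydrolysis of the enol ether with loss of water transposes the carbonyl (Stork–Danheiser sequence); no stereocentre is formed.

**Step 2**
Reactants: 5 3-[(benzyloxy)methyl]cyclopent-2-en-1-one; 6 2-(2-bromoethyl)-1,3-dioxolane
Product: 8 (3R)-3-[(benzyloxy)methyl]-3-[2-(1,3-dioxolan-2-yl)ethyl]cyclopentan-1-one, via Grignard reagent 7 (not isolated)
Conditions: Mg, THF, 25 °C; then Cu(OTf)2 (4 mol %), chiral imidazolinium salt (NHC precursor, 5 mol %; antipode giving (R)-8), Et2O, −30 °C; aqueous work-up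
Reagents that add atoms: none
Why: Copper-catalysed asymmetric conjugate addition of a Grignard reagent to a β,β-disubstituted cyclic enone is an established route to all-carbon quaternary centres, and the chiral NHC–copper complex selects the enone face so that C8 should form as (R).

**Step 3**
Reactants: 8 (3R)-3-[(benzyloxy)methyl]-3-[2-(1,3-dioxolan-2-yl)ethyl]cyclopentan-1-one
Product: 10 (4S)-4-[(benzyloxy)methyl]-4-[2-(1,3-dioxolan-2-yl)ethyl]cyclopent-2-en-1-one, via trimethylsilyl enol ether 9 (not isolated)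
Conditions: LDA, TMSCl, THF, −78 °C; then Pd(OAc)2 (1.1 equiv), MeCN, rt
Reagents that add atoms: none
Why: Kinetic deprotonation occurs at C13, away from quaternary C8, and Saegusa–Ito oxidation can only give the C13=C14 enone because C8 carries no hydrogen; this oxidation level is installed so that the enolate of step 5 can be generated at C13 only, and C8 is untouched (the descriptor changes by priority only).

**Step 4**
Reactants: 10 (4S)-4-[(benzyloxy)methyl]-4-[2-(1,3-dioxolan-2-yl)ethyl]cyclopent-2-en-1-one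
Product: 11 3-[(1S)-1-[(benzyloxy)methyl]-4-oxocyclopent-2-en-1-yl]propanal
Conditions: 1 M HCl, THF, rt
Reagents that add atoms: water, O
Why: Acid-catalysed acetal hydrolysis releases the C12 aldehyde without affecting the enone, the benzyl ether or C8.

**Step 5**
Reactants: 11 3-[(1S)-1-[(benzyloxy)methyl]-4-oxocyclopent-2-en-1-yl]propanal
Product: 13 (1R,4R,5S)-1-[(benzyloxy)methyl]-4-hydroxybicyclo[3.2.1]octan-6-one, via copper(I) enolate 12 (not isolated)
Conditions: [(Ph3P)CuH]6 (0.4 equiv), toluene/THF, −40 → 0 °C; aqueous work-up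
Reagents that add atoms: none
Why: Copper hydride delivers hydride to C14, the β-carbon of the enone, and the copper(I) enolate 12, which exists only at C13–C16, adds to the tethered C12 aldehyde; the closest known reaction type is the tandem conjugate reduction–intramolecular aldol (reductive aldol cyclisation) of enones carrying a tethered carbonyl group. Ring C (C8–C9–C11–C12–C13–C14) closes in a 6-(enolexo)-exo-trig mode and thereby bridges ring D to give the bicyclo[3.2.1]octane. C13 is set by the tether, because the three-carbon chain on C8 can only reach the enolate face cis to itself, and the C12 carbinol is expected to come from a closed, chair-like transition state with O12 gauche to the C16 carbonyl, which is immaterial because C12 is oxidised later. The step needs C13 and not C15 as the nucleophile, since closure from C15 would give a fused bicyclo[3.3.0]octane ketol that can dehydrate irreversibly; this is secured by forming the enolate through hydride delivery to C14 under aprotic, non-equilibrating conditions, so that C15 is never enolised. Chemoselectivity for the enone over the aldehyde rests on the preference of phosphine-ligated copper hydride for 1,4-reduction.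

**Step 6**
Reactants: 13 (1R,4R,5S)-1-[(benzyloxy)methyl]-4-hydroxybicyclo[3.2.1]octan-6-one
Product: 14 (1R,4R,5S)-1-[(benzyloxy)methyl]-4-[(triethylsilyl)oxy]bicyclo[3.2.1]octan-6-one
Conditions: TESCl, imidazole, DMF, 0 °C → rt
Reagents that add atoms: chlorotriethylsilane, CC[Si](Cl)(CC)CC
Why: Silyl ether formation masks the β-hydroxy ketone so that the basic methylenation that follows cannot trigger a retro-aldol cleavage.

**Step 7**
Reactants: 14 (1R,4R,5S)-1-[(benzyloxy)methyl]-4-[(triethylsilyl)oxy]bicyclo[3.2.1]octan-6-one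
Product: 15 (1R,4R,5R)-1-[(benzyloxy)methyl]-6-methylidene-4-[(triethylsilyl)oxy]bicyclo[3.2.1]octane
Conditions: Ph3PCH3Br, KOt-Bu, THF, 0 → 50 °C
Reagents that add atoms: methyltriphenylphosphonium bromide, C[P+](c1ccccc1)(c1ccccc1)c1ccccc1.[Br-]
Why: Wittig methylenation converts the C16 ketone into the exocyclic alkene; elimination toward the C13 bridgehead is impossible and no stereocentre changes.

**Step 8**
Reactants: 15 (1R,4R,5R)-1-[(benzyloxy)methyl]-6-methylidene-4-[(triethylsilyl)oxy]bicyclo[3.2.1]octane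
Product: 16 (1R,4R,5S,6R)-1-[(benzyloxy)methyl]-6-(hydroxymethyl)-4-[(triethylsilyl)oxy]bicyclo[3.2.1]octan-6-ol
Conditions: OsO4 (2 mol %), NMO, acetone/H2O, rt
Reagents that add atoms: osmium tetroxide, O=[Os](=O)(=O)=O; 4-methylmorpholine N-oxide, C[N+]1([O-])CCOCC1
Why: Upjohn dihydroxylation of the 1,1-disubstituted alkene should occur on the exo face, syn to the C14 methylene bridge, because the endo face is screened by the three-carbon bridge and the C12 silyloxy group; this sets C16 with OH exo and CH2OH endo.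

**Step 9**
Reactants: 16 (1R,4R,5S,6R)-1-[(benzyloxy)methyl]-6-(hydroxymethyl)-4-[(triethylsilyl)oxy]bicyclo[3.2.1]octan-6-ol
Product: 17 (1R,4R,5S,6R)-1-[(benzyloxy)methyl]-2',2'-dimethyl-4-[(triethylsilyl)oxy]spiro[bicyclo[3.2.1]octane-6,4'-[1,3]dioxolane]
Conditions: 2,2-dimethoxypropane, PPTS (cat.), CH2Cl2, rt
Reagents that add atoms: 2,2-dimethoxypropane, COC(C)(C)OC
Why: Acid-catalysed transacetalisation forms the five-membered acetonide of the tertiary/primary 1,2-diol, which protects it through the oxidations, the radical coupling and the reductions that follow.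

**Step 10**
Reactants: 17 (1R,4R,5S,6R)-1-[(benzyloxy)methyl]-2',2'-dimethyl-4-[(triethylsilyl)oxy]spiro[bicyclo[3.2.1]octane-6,4'-[1,3]dioxolane]
Product: 18 (1R,4R,5S,6R)-1-[(benzyloxy)methyl]-2',2'-dimethylspiro[bicyclo[3.2.1]octane-6,4'-[1,3]dioxolan]-4-ol
Conditions: TBAF, THF, 0 °C
Reagents that add atoms: none
Why: Fluoride-mediated desilylation removes the triethylsilyl ether selectively, the benzyl ether and the acetonide being inert.

**Step 11**
Reactants: 18 (1R,4R,5S,6R)-1-[(benzyloxy)methyl]-2',2'-dimethylspiro[bicyclo[3.2.1]octane-6,4'-[1,3]dioxolan]-4-ol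
Product: 19 (1R,5R,6R)-1-[(benzyloxy)methyl]-2',2'-dimethylspiro[bicyclo[3.2.1]octane-6,4'-[1,3]dioxolan]-4-one
Conditions: Dess–Martin periodinane, CH2Cl2, rt
Reagents that add atoms: none
Why: Dess–Martin oxidation gives the C12 ketone, which cannot enolise toward the C13 bridgehead and therefore cannot expel the C16 oxygen.

**Step 12**
Reactants: 19 (1R,5R,6R)-1-[(benzyloxy)methyl]-2',2'-dimethylspiro[bicyclo[3.2.1]octane-6,4'-[1,3]dioxolan]-4-one
Product: 21 (1R,5R,6R)-1-[(benzyloxy)methyl]-2',2'-dimethylspiro[bicyclo[3.2.1]oct-2-ene-6,4'-[1,3]dioxolan]-4-one, via trimethylsilyl enol ether 20 (not isolated)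
Conditions: LDA, TMSCl, THF, −78 °C; then Pd(OAc)2 (1.1 equiv), MeCN, rt
Reagents that add atoms: none
Why: C11 is the only enolisable position, so silyl enol ether formation and Saegusa–Ito dehydrogenation should give the C9=C11 enone regiospecifically.

**Step 13**
Reactants: 22 3-methylcyclohex-2-en-1-one; 23 hex-1-yne
Product: 26 (3S)-3-[(1E)-hex-1-en-1-yl]-2-(hydroxymethyl)-3-methylcyclohexan-1-one (C2 epimers), via (E)-hex-1-enyl(diisobutyl)alane 24 (not isolated), via aluminium enolate 25 (not isolated)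
Conditions: DIBAL-H, heptane, 50 °C; CuTC (10 mol %), chiral phosphinamine ligand (11 mol %; antipode giving (3S)), Et2O, −30 °C, add 22; then CH2O (monomeric, THF), −78 → −20 °C; aqueous work-up
Reagents that add atoms: formaldehyde, C=O
Why: syn-Hydroalumination gives the (E)-alkenylalane, its copper-catalysed asymmetric conjugate addition to the β-methyl enone creates the C4 quaternary centre under ligand control, and the regiodefined aluminium enolate is hydroxymethylated at C5 (tandem conjugate addition–aldol); C5 is not controlled here and is corrected in step 15.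

**Step 14**
Reactants: 26 (3S)-3-[(1E)-hex-1-en-1-yl]-2-(hydroxymethyl)-3-methylcyclohexan-1-one
Product: 27 (7aR)-1-hydroxy-7a-methylhexahydro-2-benzofuran-4(1H)-one (lactol epimers)
Conditions: O3, CH2Cl2/MeOH, −78 °C; then Me2S, −78 °C → rt
Reagents that add atoms: ozone, [O-][O+]=O
Why: Ozonolysis with reductive work-up cleaves the hexenyl group to the C19 aldehyde, which is captured by the C6 hydroxyl as a lactol; the ketone and C4 are unaffected.

**Step 15**
Reactants: 27 (7aR)-1-hydroxy-7a-methylhexahydro-2-benzofuran-4(1H)-one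
Product: 29 (3aS,7aR)-7a-methylhexahydro-2-benzofuran-1,4-dione, via C3a-epimeric keto lactone 28 (not isolated)
Conditions: TEMPO (20 mol %), PhI(OAc)2, CH2Cl2, rt; then TsOH·H2O (5 mol %), rt
Reagents that add atoms: none
Why: TEMPO/PhI(OAc)2 oxidation converts the lactol into the lactone, and acid-catalysed enolisation of the C10 ketone should then epimerise C5 to the more stable cis-fused γ-lactone (angular methyl on C4), which fixes C6 cis to C19.

**Step 16**
Reactants: 29 (3aS,7aR)-7a-methylhexahydro-2-benzofuran-1,4-dione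
Product: 30 (3aS,7aR)-7a-methyl-4-methylidenehexahydro-2-benzofuran-1(3H)-one
Conditions: Zn, CH2Br2, TiCl4, THF, 0 °C (reagent pre-formed); 29 in CH2Cl2, 0 °C → rt
Reagents that add atoms: dibromomethane, BrCBr
Why: Takai–Lombardo methylenation is non-basic and ketone-selective, so the β-acyloxy ketone should be methylenated without β-elimination or epimerisation and the lactone carbonyl is left alone; no new stereocentre is formed.

**Step 17**
Reactants: 21 (1R,5R,6R)-1-[(benzyloxy)methyl]-2',2'-dimethylspiro[bicyclo[3.2.1]oct-2-ene-6,4'-[1,3]dioxolan]-4-one; 30 (3aS,7aR)-7a-methyl-4-methylidenehexahydro-2-benzofuran-1(3H)-one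
Product: 31 7-(benzyloxy)-16,17-(isopropylidenedioxy)-12-oxo-6,7-secokaurano-19,6-lactone
Conditions: Fe(acac)3 (30 mol %), PhSiH3, EtOH/(CH2OH)2, 60 °C; 30 in excess (2.5 equiv)
Reagents that add atoms: none
Why: Iron-catalysed hydrogen-atom transfer to the 1,1-disubstituted alkene gives the tertiary C10 radical, which adds to C9 of the enone (reductive olefin–enone coupling, a Giese-type radical conjugate addition) before the α-keto radical is reduced and protonated; the radical should be attacked on the convex face of the cis-fused lactone (anti to C6 and C19) and the enone on the face opposite the C15–C16 bridge, which sets C10 and C9 as in the target.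

**Step 18**
Reactants: 31 7-(benzyloxy)-16,17-(isopropylidenedioxy)-12-oxo-6,7-secokaurano-19,6-lactone
Product: 33 7-(benzyloxy)-16,17-(isopropylidenedioxy)-6,7-secokaurano-19,6-lactone, via 12-tosylhydrazone 32 (not isolated)
Conditions: TsNHNH2, MeOH, 50 °C; concentrate; catecholborane, CHCl3, 0 °C; then NaOAc·3H2O, 60 °C
Reagents that add atoms: none
Why: Tosylhydrazone formation, hydride addition and acetate-induced loss of sulfinate and N2 (Caglioti-type deoxygenation in its catecholborane variant) remove the C12 carbonyl under conditions that leave lactone, acetonide and benzyl ether intact.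

**Step 19**
Reactants: 33 7-(benzyloxy)-16,17-(isopropylidenedioxy)-6,7-secokaurano-19,6-lactone
Product: 34 7-hydroxy-16,17-(isopropylidenedioxy)-6,7-secokaurano-19,6-lactone
Conditions: H2 (1 atm), Pd(OH)2/C, EtOAc/EtOH, rt
Reagents that add atoms: none
Why: Catalytic hydrogenolysis of the benzyl ether frees the C7 hydroxyl; nothing else in the molecule is reducible under these conditions.

**Step 20**
Reactants: 34 7-hydroxy-16,17-(isopropylidenedioxy)-6,7-secokaurano-19,6-lactone
Product: 37 benzyl 16,17-(isopropylidenedioxy)-6,7-dioxo-6,7-secokauran-19-oate, via potassium carboxylate 35 (not isolated), via diol benzyl ester 36 (not isolated)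
Conditions: KOH (1.05 equiv), MeOH/H2O, 50 °C; evaporate; BnBr, DMF, rt; extractive work-up; crude diol: Dess–Martin periodinane, CH2Cl2, 0 °C → rt
Reagents that add atoms: potassium hydroxide, [K+].[OH-]; benzyl bromide, BrCc1ccccc1
Why: Saponification opens the γ-lactone, O-alkylation of the carboxylate protects C19 as the benzyl ester, and immediate Dess–Martin oxidation converts the C6 and C7 primary alcohols into aldehydes before the γ-hydroxy ester can relactonise; C5 should keep its configuration because the aldehyde is formed under non-basic conditions.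

**Step 21**
Reactants: 37 benzyl 16,17-(isopropylidenedioxy)-6,7-dioxo-6,7-secokauran-19-oate
Product: 38 16,17-(isopropylidenedioxy)-6,7-dioxo-6,7-secokauran-19-oic acid
Conditions: H2 (1 atm), 10% Pd/C, EtOAc, rt
Reagents that add atoms: none
Why: Catalytic hydrogenolysis of the benzyl ester at 1 atm should be faster than reduction of the two hindered aliphatic aldehydes and liberates the C19 acid.

**Step 22**
Reactants: 38 16,17-(isopropylidenedioxy)-6,7-dioxo-6,7-secokauran-19-oic acid
Product: 39 16,17-dihydroxy-6,7-dioxo-6,7-secokauran-19-oic acid (target)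
Conditions: AcOH/H2O (4:1), 40 °C
Reagents that add atoms: none
Why: Mild acid-catalysed acetal hydrolysis releases the C16/C17 diol without epimerising C5.

**Compound list**
1 | 3-ethoxycyclopent-2-en-1-one | CCOC1=CC(=O)CC1 | starting material
2 | tributyl[(benzyloxy)methyl]stannane | CCCC[Sn](CCCC)(CCCC)COCc1ccccc1 | starting material
3 | (benzyloxy)methyllithium | [Li]COCc1ccccc1 | intermediate
4 | lithium 1-[(benzyloxy)methyl]-3-ethoxycyclopent-2-en-1-olate (racemic 1,2-adduct) | CCOC1=CC(O[Li])(COCc2ccccc2)CC1 | intermediate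
5 | 3-[(benzyloxy)methyl]cyclopent-2-en-1-one | O=C1C=C(COCc2ccccc2)CC1 | intermediate
6 | 2-(2-bromoethyl)-1,3-dioxolane | BrCCC1OCCO1 | starting material
7 | [2-(1,3-dioxolan-2-yl)ethyl]magnesium bromide | Br[Mg]CCC1OCCO1 | intermediate
8 | (3R)-3-[(benzyloxy)methyl]-3-[2-(1,3-dioxolan-2-yl)ethyl]cyclopentan-1-one | O1CCOC1CC[C@@]1(COCc2ccccc2)CCC(=O)C1 | intermediate
9 | {[(4R)-4-[(benzyloxy)methyl]-4-[2-(1,3-dioxolan-2-yl)ethyl]cyclopent-1-en-1-yl]oxy}trimethylsilane | O1CCOC1CC[C@@]1(COCc2ccccc2)CC=C(O[Si](C)(C)C)C1 | intermediate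
10 | (4S)-4-[(benzyloxy)methyl]-4-[2-(1,3-dioxolan-2-yl)ethyl]cyclopent-2-en-1-one | O1CCOC1CC[C@@]1(COCc2ccccc2)C=CC(=O)C1 | intermediate
11 | 3-[(1S)-1-[(benzyloxy)methyl]-4-oxocyclopent-2-en-1-yl]propanal | O=CCC[C@@]1(COCc2ccccc2)C=CC(=O)C1 | intermediate
12 | copper(I) (4R)-4-[(benzyloxy)methyl]-4-(3-oxopropyl)cyclopent-1-en-1-olate (phosphine ligands omitted) | O=CCC[C@@]1(COCc2ccccc2)CC=C(O[Cu])C1 | intermediate
13 | (1R,4R,5S)-1-[(benzyloxy)methyl]-4-hydroxybicyclo[3.2.1]octan-6-one (4-OH on the side of the carbonyl bridge) | C1C[C@@H](O)[C@@H]2C[C@@]1(COCc3ccccc3)CC2=O | intermediate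
14 | (1R,4R,5S)-1-[(benzyloxy)methyl]-4-[(triethylsilyl)oxy]bicyclo[3.2.1]octan-6-one | C1C[C@@H](O[Si](CC)(CC)CC)[C@@H]2C[C@@]1(COCc3ccccc3)CC2=O | intermediate
15 | (1R,4R,5R)-1-[(benzyloxy)methyl]-6-methylidene-4-[(triethylsilyl)oxy]bicyclo[3.2.1]octane | C1C[C@@H](O[Si](CC)(CC)CC)[C@@H]2C[C@@]1(COCc3ccccc3)CC2=C | intermediate
16 | (1R,4R,5S,6R)-1-[(benzyloxy)methyl]-6-(hydroxymethyl)-4-[(triethylsilyl)oxy]bicyclo[3.2.1]octan-6-ol (6-OH exo) | C1C[C@@H](O[Si](CC)(CC)CC)[C@@H]2C[C@@]1(COCc3ccccc3)C[C@]2(O)CO | intermediate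
17 | (1R,4R,5S,6R)-1-[(benzyloxy)methyl]-2',2'-dimethyl-4-[(triethylsilyl)oxy]spiro[bicyclo[3.2.1]octane-6,4'-[1,3]dioxolane] | C1C[C@@H](O[Si](CC)(CC)CC)[C@@H]2C[C@@]1(COCc3ccccc3)C[C@]2(OC(C)(C)O4)C4 | intermediate
18 | (1R,4R,5S,6R)-1-[(benzyloxy)methyl]-2',2'-dimethylspiro[bicyclo[3.2.1]octane-6,4'-[1,3]dioxolan]-4-ol | C1C[C@@H](O)[C@@H]2C[C@@]1(COCc3ccccc3)C[C@]2(OC(C)(C)O4)C4 | intermediate
19 | (1R,5R,6R)-1-[(benzyloxy)methyl]-2',2'-dimethylspiro[bicyclo[3.2.1]octane-6,4'-[1,3]dioxolan]-4-one | C1CC(=O)[C@@H]2C[C@@]1(COCc3ccccc3)C[C@]2(OC(C)(C)O4)C4 | intermediate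
20 | trimethylsilyl enol ether of 19 (C11=C12, kaurane numbering) | C1C=C(O[Si](C)(C)C)[C@@H]2C[C@@]1(COCc3ccccc3)C[C@]2(OC(C)(C)O4)C4 | intermediate
21 | (1R,5R,6R)-1-[(benzyloxy)methyl]-2',2'-dimethylspiro[bicyclo[3.2.1]oct-2-ene-6,4'-[1,3]dioxolan]-4-one | C1=CC(=O)[C@@H]2C[C@@]1(COCc3ccccc3)C[C@]2(OC(C)(C)O4)C4 | intermediate
22 | 3-methylcyclohex-2-en-1-one | CC1=CC(=O)CCC1 | starting material
23 | hex-1-yne | CCCCC#C | starting material
24 | (E)-hex-1-en-1-yl(diisobutyl)alane | CCCC/C=C/[Al](CC(C)C)CC(C)C | intermediate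
25 | diisobutylaluminium (3S)-3-[(1E)-hex-1-en-1-yl]-3-methylcyclohex-1-en-1-olate | CC(C)C[Al](CC(C)C)OC=1CCC[C@@](C)(/C=C/CCCC)C=1 | intermediate
26 | (3S)-3-[(1E)-hex-1-en-1-yl]-2-(hydroxymethyl)-3-methylcyclohexan-1-one (C2 epimers) | O=C1CCC[C@@](C)(/C=C/CCCC)C1CO | intermediate
27 | (7aR)-1-hydroxy-7a-methylhexahydro-2-benzofuran-4(1H)-one (lactol; epimers at C1 and C3a) | O=C1CCC[C@@](C)(C(O)OC2)C12 | intermediate
28 | (7aR)-7a-methylhexahydro-2-benzofuran-1,4-dione (C3a epimers) | O=C1CCC[C@@](C)(C(=O)OC2)C12 | intermediate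
29 | (3aS,7aR)-7a-methylhexahydro-2-benzofuran-1,4-dione (cis-fused) | O=C1CCC[C@@](C)(C(=O)OC2)[C@H]12 | intermediate
30 | (3aS,7aR)-7a-methyl-4-methylidenehexahydro-2-benzofuran-1(3H)-one (cis-fused) | C=C1CCC[C@@](C)(C(=O)OC2)[C@H]12 | intermediate
31 | 7-(benzyloxy)-16,17-(isopropylidenedioxy)-12-oxo-6,7-secokaurano-19,6-lactone (C4, C5, C8, C9, C10, C13, C16 as in the target; 16-O exo) | C[C@@]1([C@@H]2CC(=O)[C@@H]3C[C@@]2(COCc6ccccc6)C[C@]3(OC(C)(C)O4)C4)CCC[C@@](C)(C(=O)OC5)[C@H]15 | intermediate
32 | 12-(4-methylbenzenesulfonyl)hydrazone of 31 | C[C@@]1([C@@H]2CC(=NNS(=O)(=O)c7ccc(C)cc7)[C@@H]3C[C@@]2(COCc6ccccc6)C[C@]3(OC(C)(C)O4)C4)CCC[C@@](C)(C(=O)OC5)[C@H]15 | intermediate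
33 | 7-(benzyloxy)-16,17-(isopropylidenedioxy)-6,7-secokaurano-19,6-lactone (stereocentres as in the target) | C[C@@]1([C@@H]2CC[C@@H]3C[C@@]2(COCc6ccccc6)C[C@]3(OC(C)(C)O4)C4)CCC[C@@](C)(C(=O)OC5)[C@H]15 | intermediate
34 | 7-hydroxy-16,17-(isopropylidenedioxy)-6,7-secokaurano-19,6-lactone (stereocentres as in the target) | C[C@@]1([C@@H]2CC[C@@H]3C[C@@]2(CO)C[C@]3(OC(C)(C)O4)C4)CCC[C@@](C)(C(=O)OC5)[C@H]15 | intermediate
35 | potassium 6,7-dihydroxy-16,17-(isopropylidenedioxy)-6,7-secokauran-19-oate | C[C@@]1([C@@H]2CC[C@@H]3C[C@@]2(CO)C[C@]3(OC(C)(C)O4)C4)CCC[C@@](C)(C(=O)[O-])[C@H]1CO.[K+] | intermediate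
36 | benzyl 6,7-dihydroxy-16,17-(isopropylidenedioxy)-6,7-secokauran-19-oate | C[C@@]1([C@@H]2CC[C@@H]3C[C@@]2(CO)C[C@]3(OC(C)(C)O4)C4)CCC[C@@](C)(C(=O)OCc5ccccc5)[C@H]1CO | intermediate
37 | benzyl 16,17-(isopropylidenedioxy)-6,7-dioxo-6,7-secokauran-19-oate | C[C@@]1([C@@H]2CC[C@@H]3C[C@@]2(C=O)C[C@]3(OC(C)(C)O4)C4)CCC[C@@](C)(C(=O)OCc5ccccc5)[C@H]1C=O | intermediate
38 | 16,17-(isopropylidenedioxy)-6,7-dioxo-6,7-secokauran-19-oic acid | C[C@@]1([C@@H]2CC[C@@H]3C[C@@]2(C=O)C[C@]3(OC(C)(C)O4)C4)CCC[C@@](C)(C(=O)O)[C@H]1C=O | intermediate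
39 | 16,17-dihydroxy-6,7-dioxo-6,7-secokauran-19-oic acid, CNP0159160.1 (16-OH exo) | C[C@@]1([C@@H]2CC[C@@H]3C[C@@]2(C=O)C[C@]3(O)CO)CCC[C@@](C)(C(=O)O)[C@H]1C=O | target

**Totals**
Total step count: 22.
Longest linear sequence: 18 steps (steps 1–12 and 17–22, from 1); the ring-A branch (steps 13–16) adds 4.

**Steps most likely to fail**

1. Step 17 (fragment coupling). C9 is flanked by quaternary C8, so radical addition may be slow and hydrogenation of the C10 radical or conjugate reduction of the enone may win; facial control at C10 may also be incomplete. Fallback, setting out from 30 and returning at 31: Mukaiyama hydration of 30 (Co(acac)2, PhSiH3, O2) gives tertiary alcohol F1. Acylation with methyl chlorooxoacetate (Et3N, DMAP) gives methyl oxalate F2. One equivalent of CsOH hydrolyses only the oxalate ester to caesium oxalate F3. Visible-light photoredox coupling of F3 with enone 21 (Ir photocatalyst, DME/DMF, water, blue light) generates the same C10 radical by double decarboxylation under redox-neutral conditions, with no hydride source to consume either partner, and gives 31.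

2. Step 5 (key step). Copper hydride may reduce the aldehyde, or the copper enolate may be protonated before it cyclises, leaving the simple conjugate-reduction product. Fallback, setting out from 8 and returning at 13: hydrolysis of the dioxolane of 8 (1 M HCl, THF) gives saturated keto aldehyde F4. Amine catalysis (pyrrolidine/AcOH or proline) forms the less hindered C13 enamine, which closes ring C by a direct intramolecular aldol reaction to 13. Steps 3–5 are bypassed.

3. Step 20. The γ-hydroxy benzyl ester 36 may relactonise to 34 before it is oxidised, or the hindered lactone may open incompletely. Fallback, setting out from 34 and returning at 37: after saponification to 35, excess TESCl/imidazole silylates both hydroxyls and the carboxylate to give tris-silyl compound F5. Mild K2CO3 in aqueous MeOH cleaves only the silyl ester to give bis-TES ether acid F6. Cs2CO3/BnBr gives bis-TES ether benzyl ester F7. Swern oxidation ((COCl)2, DMSO, then Et3N) converts the two primary triethylsilyl ethers directly into aldehydes and gives 37, so a free γ-hydroxy ester never exists.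

**Further compounds**
F1 | step 17 | (3aS,7aR)-4-hydroxy-4,7a-dimethylhexahydro-2-benzofuran-1(3H)-one (OH trans to the lactone) | C[C@@]1(O)CCC[C@@](C)(C(=O)OC2)[C@H]12
F2 | step 17 | methyl oxalate of F1 | C[C@@]1(OC(=O)C(=O)OC)CCC[C@@](C)(C(=O)OC2)[C@H]12
F3 | step 17 | caesium oxalate of F1 | C[C@@]1(OC(=O)C(=O)[O-])CCC[C@@](C)(C(=O)OC2)[C@H]12.[Cs+]
F4 | step 5 | 3-[(1R)-1-[(benzyloxy)methyl]-3-oxocyclopentyl]propanal | O=CCC[C@@]1(COCc2ccccc2)CCC(=O)C1
F5 | step 20 | triethylsilyl 16,17-(isopropylidenedioxy)-6,7-bis[(triethylsilyl)oxy]-6,7-secokauran-19-oate | C[C@@]1([C@@H]2CC[C@@H]3C[C@@]2(CO[Si](CC)(CC)CC)C[C@]3(OC(C)(C)O4)C4)CCC[C@@](C)(C(=O)O[Si](CC)(CC)CC)[C@H]1CO[Si](CC)(CC)CC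
F6 | step 20 | 16,17-(isopropylidenedioxy)-6,7-bis[(triethylsilyl)oxy]-6,7-secokauran-19-oic acid | C[C@@]1([C@@H]2CC[C@@H]3C[C@@]2(CO[Si](CC)(CC)CC)C[C@]3(OC(C)(C)O4)C4)CCC[C@@](C)(C(=O)O)[C@H]1CO[Si](CC)(CC)CC
F7 | step 20 | benzyl 16,17-(isopropylidenedioxy)-6,7-bis[(triethylsilyl)oxy]-6,7-secokauran-19-oate | C[C@@]1([C@@H]2CC[C@@H]3C[C@@]2(CO[Si](CC)(CC)CC)C[C@]3(OC(C)(C)O4)C4)CCC[C@@](C)(C(=O)OCc5ccccc5)[C@H]1CO[Si](CC)(CC)CC
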